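Compound numbers are those of the steps below. Primed locants refer to ring B as in the target (C1' on the ester carbonyl, C6' bearing the methyl group); the systematic names of intermediates number the same benzoyl ring from the other side, so that C6' is position 2 of the benzoyl group.

## Analysis of the target

Target 18 is a depside. Ring A is a methyl salicylate (C1 CO2CH3, C2 OH, C3 CH3, C4 O-acyl, C5 H, C6 CH3), esterified through its C4 oxygen with ring B, a hexasubstituted benzoyl group (C1' on the ester carbonyl, C2' OH, C3' CHO, C4' OH, C5' OH, C6' CH3). There is no stereocentre, so every selectivity question concerns regiochemistry or chemoselectivity. The sensitive groups are the aryl ester (an acyl donor toward bases and nucleophiles), the aldehyde lying between two phenols, the methyl ester, and the 2',4',5'-trioxygenated ring B, which oxidises easily once its phenols are free. The synthesis is hard because the linking ester joins a benzoic acid with two ortho substituents to a phenol flanked by a methyl group, because ring B has no free position and ring A only one, and because five oxygen functions must be told apart. The strategy rests on ring A: C2, C3, C4 and C5 carry O, CH3, O and H, which is the pattern of the ester carbon, α-carbon, ketone carbon and γ-methyl of keto ester 8. The oxygen on C4, the ketone oxygen of 8, is also the oxygen of the depside ester, and C1 and C6 carry CO2CH3 and CH3 exactly as the two alkyne carbons of 12 do. The depside ester can therefore be made early as an enol ester (10) and ring A closed around it by cycloaddition of diene 11 with 12.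

## Retrosynthetic reasoning

**18 to 17.** The last bond cut is the O–CH3 bond at C4'. Keeping this oxygen as a methyl ether until the end means ring B is never a free triol before the electron-withdrawing aldehyde is in place. The ether in 17 is the only one lying ortho to the formyl group and to a free phenol, so a chelating boron Lewis acid can remove it while the methyl ester of ring A stays.

**17 to 16.** The C3'–CHO bond is cut next. C3' is the only unsubstituted carbon of ring B and lies ortho to the C2' phenol and the C4' methoxy group. The single free carbon of ring A (C5) sits on a ring deactivated by its ester. Putting the aldehyde in late keeps it away from the amide base, the thermal step and the hydrogenolysis.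

**16 to 15.** The two O–benzyl bonds at C2' and C5' are cut. Benzyl is chosen because it survives amide base, 110 °C and aqueous acid, and because it can be removed by hydrogenolysis while no aldehyde is present.

**15 to 11 and 12.** Ring A is opened at C1–C2 and C5–C6. These two bonds separate the carbons with the 1,3-dioxygen pattern (C2 to C5) from the two carbons carrying ester and methyl (C1, C6), so the pieces are the four-carbon unit of 8 and the ynoate 12, each with its substituents in place and no oxidation-state change needed. Cutting the ester C–O bond instead would be the usual depside disconnection, but it puts the whole difficulty into acylating a hindered phenol with a di-ortho-substituted acid. The chosen cut gains one ring, two C–C bonds and all five substituents of ring A in one operation. The forward reaction must join the methylene terminus of 11 to the methyl-bearing carbon of 12 and the ketene acetal carbon to the ester-bearing carbon. It must then shed the methoxy and silyl groups of the ketene acetal so that C2 emerges as a free phenol next to the ester.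

**11 to 10.** The O–Si bond and the γ C–H bond are cut. Diene 11 is the silylated dienolate of enol ester 10. The forward step must remove a proton from the γ-methyl of 10 and trap the dienolate on oxygen before the aroyloxy group can leave or migrate.

**10 to 7 and 8 (through 9).** The depside C–O bond is cut here, at the stage where the oxygen belongs to the enolate of 8 and not to a hindered phenol. The forward reaction needs O-acylation rather than C-acylation, which the hindered, acylium-like chloride 9 and a dissociated enolate favour.

**7 to 6 to 5.** The C1'–carboxyl bond is cut. The carboxyl carbon enters as a formyl group at the ring carbon of 5 that is para to the methoxy group and ortho to a benzyloxy group, and 6 is then oxidised to 7. The other free carbon of 5 lies between two alkoxy groups and is less reactive toward a bulky electrophile.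

**5 to 2 and 3 (through 4), and 2 to 1.** The two O–benzyl bonds are cut back to hydroquinone 4, which comes from quinone 2 by reduction; each of the two phenol oxygens of 4 takes up one molecule of 3. The C–O bond para to the hydroxyl of 1 is cut last. Both ortho positions of 1 are blocked, so oxidation can only give the para-quinone, and the methoxy, methyl and two oxygen positions of ring B are then fixed unambiguously.

## Alternatives that were turned down

**Alternative 1:** ring B by ketene capture and aldol aromatization.
- Disconnection: the depside C–O bond and C1'–C6' of ring B, so that ring B grows from an open chain on the oxygen of ring A.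
- Forward key step: the diketo-dioxinone A2 is heated with the ring A phenol A3. Cycloreversion of the dioxinone releases an acylketene that the C4 phenol of A3 traps. Amine base and then acid close ring B by aldol condensation between C1' and C6' to give A1.
- For: the ester is made by a ketene, the least hindered acylating agent there is, before ring B exists. A3 can be bought. A1 has both the C2' and C4' phenols free, so formylation at C3' falls between two hydroxyl groups and only one benzyl ether remains to be removed.
- Against: the C5' oxygen must ride as a benzyloxy group on the carbon between two ketones of A2. That centre enolises readily and can eliminate, and A2 itself needs several steps of dioxinone dienolate acylation. The open-chain triketo aryl ester is an activated ester, and an enol oxygen further along the chain can lactonise onto it and eject A3 before the aldol closes the ring.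
- Comparison: Alternative 1 is one step shorter after the key step and needs no Lewis-acid demethylation, so on those points it is stronger. The chosen route instead fixes the ring B oxygen pattern on a stable aromatic compound (7) before the risky step, and its ester carbonyl is shielded by two ortho substituents while ring A forms.

**Alternative 2:** ring B from a silyloxyfuran and an ynoate ester.
- Disconnection: C2'–C1' and C5'–C6' of ring B.
- Forward key step: furan A5 adds across the alkyne of A6, the but-2-ynoate ester of the ring A phenol. The oxygen-bridged adduct opens under the push of the silyloxy group and enolises to the hydroquinone A4.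
- For: A4 is the same substance as compound 16 of the chosen route, reached with no protecting group on ring B and from two fragments that are each about one step from purchased material. In step count this is clearly the shortest plan.
- Against: the diene is an aromatic furan, which must give up its aromaticity and tends to stop after conjugate addition at its C5 without closing the second bond. The dienophile is again a β-methyl ynoate, but here it is the advanced fragment and cannot be used in excess. The aryl ynoate is also an acyl donor, and the product is formed as an unprotected hydroquinone at high temperature.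
- Comparison: the two routes share the end game from 16, so the comparison is only about how 16 is reached. Alternative 2 is much shorter. The chosen route offers a non-aromatic, more nucleophilic diene, a cheap dienophile used in excess, and a hydroquinone that stays benzylated through the thermal step.

**Alternative 3:** three-component palladium aryloxycarbonylation.
- Disconnection: C1'–C(=O) and C(=O)–O; no ring is formed.
- Forward key step: aryl iodide A8, carbon monoxide A9 and the phenol A3 are joined by a palladium–bisphosphine catalyst with an amine base to give A7.
- For: it is the most convergent plan. Ring B arrives fully substituted with the aldehyde in place, so there is no late formylation and only deprotection remains. Phenoxycarbonylation of aryl iodides is an established reaction type.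
- Against: A8 is a hexasubstituted benzene whose iodide is flanked by a methyl and a benzyloxy group, so oxidative addition to zerovalent palladium is slow. The acylpalladium intermediate must then be captured by a hindered, weakly nucleophilic phenoxide in competition with reduction of the C–I bond. Making A8 takes at least as many steps as making 7. The benzyl ethers of A7 would have to be hydrogenolysed beside an aromatic aldehyde, which can be over-reduced.
- Comparison: Alternative 3 is stronger in convergence and in avoiding late formylation. The chosen route avoids a late metal-catalysed carbonylation at a crowded carbon, removes the benzyl groups before the aldehyde exists, and forms the ester bond on a small enolate where O-acylation is easy.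

Key step: step 7

Remark: keto ester 8 is used as the racemate because its stereocentre disappears on enolisation; enol ester 10 is drawn as the E isomer, and any Z isomer leads to the same diene 11.

## Route

Step 1
Reactants: 1 2-methoxy-6-methylphenol
Product: 2 2-methoxy-6-methyl-1,4-benzoquinone
Conditions: ON(SO3K)2 (Fremy's salt, 2.2 equiv), KH2PO4, H2O/acetone, 0 °C to rt
Reagents that add atoms: potassium nitrosodisulfonate, [K+].[K+].[O]N(S(=O)(=O)[O-])S(=O)(=O)[O-]
Why: Teuber oxidation: the phenoxyl radical is captured at the free para carbon by a second nitrosodisulfonate radical and the adduct collapses to the quinone; both ortho positions of 1 are blocked, so only the 1,4-quinone can form.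

Step 2
Reactants: 2 2-methoxy-6-methyl-1,4-benzoquinone; 3 benzyl bromide (two equivalents are incorporated)
Product: 5 2,5-bis(benzyloxy)-1-methoxy-3-methylbenzene, via 2-methoxy-6-methylbenzene-1,4-diol 4 (not isolated)
Conditions: Na2S2O4, EtOAc/H2O, rt, argon; crude 4, then 3 (2.5 equiv), K2CO3, DMF, 60 °C
Reagents that add atoms: benzyl bromide (the second equivalent of 3), BrCc1ccccc1
Why: Dithionite reduction of the quinone followed by a twofold Williamson etherification, in which each phenoxide oxygen of 4 displaces bromide from one molecule of 3; the air-sensitive hydroquinone 4 is alkylated without purification.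

Step 3
Reactants: 5 2,5-bis(benzyloxy)-1-methoxy-3-methylbenzene
Product: 6 3,6-bis(benzyloxy)-4-methoxy-2-methylbenzaldehyde
Conditions: POCl3, DMF, 0 to 75 °C; then aq. NaOAc
Reagents that add atoms: N,N-dimethylformamide, CN(C)C=O; water, O
Why: Vilsmeier–Haack formylation; the carbon para to the methoxy group and ortho to a benzyloxy group is attacked, the position at which orcinol diethers and 1,2,4-trialkoxybenzenes are formylated, while the other free carbon lies between two alkoxy groups and is activated only from ortho positions.

Step 4
Reactants: 6 3,6-bis(benzyloxy)-4-methoxy-2-methylbenzaldehyde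
Product: 7 3,6-bis(benzyloxy)-4-methoxy-2-methylbenzoic acid
Conditions: NaClO2, NaH2PO4, 2-methyl-2-butene, t-BuOH/THF/H2O, rt
Reagents that add atoms: sodium chlorite, [Na+].[O-]Cl=O
Why: Pinnick oxidation; chlorous acid oxidises even di-ortho-substituted benzaldehydes, and the alkene scavenges hypochlorous acid so that the electron-rich ring is not chlorinated.

Step 5
Reactants: 7 3,6-bis(benzyloxy)-4-methoxy-2-methylbenzoic acid; 8 methyl 2-methyl-3-oxobutanoate
Product: 10 (E)-4-methoxy-3-methyl-4-oxobut-2-en-2-yl 3,6-bis(benzyloxy)-4-methoxy-2-methylbenzoate, via 3,6-bis(benzyloxy)-4-methoxy-2-methylbenzoyl chloride 9 (not isolated)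
Conditions: 7, (COCl)2, DMF (cat.), CH2Cl2, 0 °C to rt, evaporate; 8, NaH, THF/DMPU, 0 °C, then crude 9, 0 °C to rt
Reagents that add atoms: none
Why: O-acylation of a β-keto ester enolate: the dissociated sodium enolate reacts at oxygen with the hard, hindered aroyl chloride, whereas C-acylation would have to build a quaternary carbon beside a di-ortho-substituted aryl ketone; the unchelated enolate should give mainly the E enol ester, whose γ-methyl lies cis to the ester as step 6 prefers.

Step 6
Reactants: 10 (E)-4-methoxy-3-methyl-4-oxobut-2-en-2-yl 3,6-bis(benzyloxy)-4-methoxy-2-methylbenzoate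
Product: 11 3-[methoxy(trimethylsilyloxy)methylidene]but-1-en-2-yl 3,6-bis(benzyloxy)-4-methoxy-2-methylbenzoate
Conditions: LiN(i-Pr)2 and Me3SiCl premixed, THF, −78 °C, then add 10; warm, evaporate, pentane, filter under argon
Reagents that add atoms: chlorotrimethylsilane, C[Si](C)(C)Cl
Why: γ-Deprotonation of a β-oxygenated enoate and O-silylation of the dienolate, the way 1-alkoxy-1-silyloxy-3-oxybutadienes are made from β-alkoxy and β-silyloxy crotonates; the silyl chloride is present from the start so that the lithium dienolate is trapped before it can expel the aroate or before the base turns to the C6' methyl group, and the aroyl carbonyl is screened by its two ortho substituents.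

Step 7
Reactants: 11 3-[methoxy(trimethylsilyloxy)methylidene]but-1-en-2-yl 3,6-bis(benzyloxy)-4-methoxy-2-methylbenzoate; 12 methyl but-2-ynoate
Product: 15 methyl 4-[3,6-bis(benzyloxy)-4-methoxy-2-methylbenzoyloxy]-2-hydroxy-3,6-dimethylbenzoate, via silyl ketal cycloadduct 13 (not isolated), via cyclohexadienone 14 (not isolated)
Conditions: 12 (5 equiv), toluene, 110 °C, sealed tube; then 1 M HCl, THF, 0 °C to rt
Reagents that add atoms: none
Why: This is a Diels–Alder reaction of normal electron demand in which the ketene acetal and the enol ester oxygen both push electron density onto the terminal methylene of 11, while the ester of 12 makes its methyl-bearing β-carbon the electrophilic end. The C5–C6 bond therefore forms ahead of the C1–C2 bond in an asynchronous transition state, and in the stepwise limit a conjugate addition is followed by closure of the ester-stabilised anion onto the dioxygenated cation. The closest known reaction type is the cycloaddition of 1-alkoxy-1-silyloxy-3-oxybutadienes with alkynoates followed by aromatisation to salicylates. Ring A closes as a six-membered carbocycle by intermolecular [4+2] cycloaddition, both ring bonds being formed in this step to give 13. Aqueous acid then hydrolyses the silyl methyl ketal at C2 of 13 to the ketone 14 with loss of trimethylsilanol and methanol, and the C5 methylene of 14 enolises at once to give the aromatic phenol. No stereocentre is created in the product, since the C2 centre of 13 is racemic and is destroyed. The step needs regioselectivity, which the matched polarisation of the two partners secures and which places the new phenol ortho to the methyl ester. It also needs the aryl ester to survive, which it should because neither base nor nucleophile is present and its carbonyl is flanked by the C2' benzyloxy and C6' methyl groups.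

Step 8
Reactants: 15 methyl 4-[3,6-bis(benzyloxy)-4-methoxy-2-methylbenzoyloxy]-2-hydroxy-3,6-dimethylbenzoate
Product: 16 methyl 4-(3,6-dihydroxy-4-methoxy-2-methylbenzoyloxy)-2-hydroxy-3,6-dimethylbenzoate
Conditions: H2 (1 atm), 10% Pd/C, EtOAc, rt
Reagents that add atoms: none
Why: Hydrogenolysis of aryl benzyl ethers; the aryl ester and the methyl ester are inert, and the step is placed before the aldehyde exists so that no formyl group meets hydrogen; 16 is a hydroquinone and is carried on under argon.

Step 9
Reactants: 16 methyl 4-(3,6-dihydroxy-4-methoxy-2-methylbenzoyloxy)-2-hydroxy-3,6-dimethylbenzoate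
Product: 17 methyl 4-(3-formyl-2,5-dihydroxy-4-methoxy-6-methylbenzoyloxy)-2-hydroxy-3,6-dimethylbenzoate
Conditions: Cl2CHOCH3, TiCl4, CH2Cl2, −20 to 0 °C; then 1 M HCl
Reagents that add atoms: dichloromethyl methyl ether, COC(Cl)Cl; water, O
Why: Rieche formylation of a phenol: titanium bound to the C2' phenolate delivers the electrophile to the ortho carbon C3', the only unsubstituted position of the electron-rich ring B, whereas the single free carbon of ring A (C5) belongs to a ring deactivated by its titanium-chelated salicylate ester.

Step 10
Reactants: 17 methyl 4-(3-formyl-2,5-dihydroxy-4-methoxy-6-methylbenzoyloxy)-2-hydroxy-3,6-dimethylbenzoate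
Product: 18 methyl 4-(3-formyl-2,4,5-trihydroxy-6-methylbenzoyloxy)-2-hydroxy-3,6-dimethylbenzoate
Conditions: BCl3, CH2Cl2, −78 to 0 °C; then H2O
Reagents that add atoms: none
Why: Chelation-controlled ether cleavage: boron held between the C4' methoxy oxygen and the neighbouring formyl oxygen or C5' phenolate activates the methyl group for attack by chloride, the known selectivity of BCl3 for methyl ethers ortho to a carbonyl group; the methyl ester and the aryl ester are not cleaved at this temperature.

## Compound list

1 | 2-methoxy-6-methylphenol | COc1cccc(C)c1O | starting material
2 | 2-methoxy-6-methyl-1,4-benzoquinone | COC1=CC(=O)C=C(C)C1=O | intermediate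
3 | benzyl bromide | BrCc1ccccc1 | starting material
4 | 2-methoxy-6-methylbenzene-1,4-diol | COc1cc(O)cc(C)c1O | intermediate
5 | 2,5-bis(benzyloxy)-1-methoxy-3-methylbenzene | COc1cc(OCc2ccccc2)cc(C)c1OCc1ccccc1 | intermediate
6 | 3,6-bis(benzyloxy)-4-methoxy-2-methylbenzaldehyde | COc1cc(OCc2ccccc2)c(C=O)c(C)c1OCc1ccccc1 | intermediate
7 | 3,6-bis(benzyloxy)-4-methoxy-2-methylbenzoic acid | COc1cc(OCc2ccccc2)c(C(=O)O)c(C)c1OCc1ccccc1 | intermediate
8 | methyl 2-methyl-3-oxobutanoate (racemic) | CC(=O)C(C)C(=O)OC | starting material
9 | 3,6-bis(benzyloxy)-4-methoxy-2-methylbenzoyl chloride | COc1cc(OCc2ccccc2)c(C(Cl)=O)c(C)c1OCc1ccccc1 | intermediate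
10 | (E)-4-methoxy-3-methyl-4-oxobut-2-en-2-yl 3,6-bis(benzyloxy)-4-methoxy-2-methylbenzoate | COC(=O)/C(C)=C(\C)OC(=O)c1c(C)c(OCc2ccccc2)c(OC)cc1OCc1ccccc1 | intermediate
11 | 3-[methoxy(trimethylsilyloxy)methylidene]but-1-en-2-yl 3,6-bis(benzyloxy)-4-methoxy-2-methylbenzoate (ketene acetal geometry not defined) | COC(O[Si](C)(C)C)=C(C)C(=C)OC(=O)c1c(C)c(OCc2ccccc2)c(OC)cc1OCc1ccccc1 | intermediate
12 | methyl but-2-ynoate | CC#CC(=O)OC | starting material
13 | methyl 4-[3,6-bis(benzyloxy)-4-methoxy-2-methylbenzoyloxy]-6-methoxy-2,5-dimethyl-6-(trimethylsilyloxy)cyclohexa-1,4-diene-1-carboxylate (racemic) | COC(=O)C1=C(C)CC(OC(=O)c2c(C)c(OCc3ccccc3)c(OC)cc2OCc2ccccc2)=C(C)C1(OC)O[Si](C)(C)C | intermediate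
14 | methyl 4-[3,6-bis(benzyloxy)-4-methoxy-2-methylbenzoyloxy]-2,5-dimethyl-6-oxocyclohexa-1,4-diene-1-carboxylate | COC(=O)C1=C(C)CC(OC(=O)c2c(C)c(OCc3ccccc3)c(OC)cc2OCc2ccccc2)=C(C)C1=O | intermediate
15 | methyl 4-[3,6-bis(benzyloxy)-4-methoxy-2-methylbenzoyloxy]-2-hydroxy-3,6-dimethylbenzoate | COC(=O)c1c(C)cc(OC(=O)c2c(C)c(OCc3ccccc3)c(OC)cc2OCc2ccccc2)c(C)c1O | intermediate
16 | methyl 4-(3,6-dihydroxy-4-methoxy-2-methylbenzoyloxy)-2-hydroxy-3,6-dimethylbenzoate | COC(=O)c1c(C)cc(OC(=O)c2c(C)c(O)c(OC)cc2O)c(C)c1O | intermediate
17 | methyl 4-(3-formyl-2,5-dihydroxy-4-methoxy-6-methylbenzoyloxy)-2-hydroxy-3,6-dimethylbenzoate | COC(=O)c1c(C)cc(OC(=O)c2c(C)c(O)c(OC)c(C=O)c2O)c(C)c1O | intermediate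
18 | methyl 4-(3-formyl-2,4,5-trihydroxy-6-methylbenzoyloxy)-2-hydroxy-3,6-dimethylbenzoate (CNP0216802.0) | COC(=O)c1c(C)cc(OC(=O)c2c(C)c(O)c(O)c(C=O)c2O)c(C)c1O | target

## Step count and least certain steps

Total step count: 10. Longest linear sequence: 10 steps (1 to 18); compounds 3, 8 and 12 are purchased.

**Step 7 (key step).** The acyloxy group makes diene 11 less nucleophilic than its silyloxy relatives, and 12 is a β-substituted, sluggish dienophile. At the temperature needed, loss of the silyl and aroyloxy groups from 11, silyl migration to carbon and protodesilylation back to 10 may outrun the cycloaddition. A second risk is aromatisation with loss of trimethylsilanol in place of methanol, which would leave the C2 oxygen methylated; such an ether lies ortho to the ester carbonyl and would be cleaved by BCl3 in step 10. Fallback: keep diene 11 but replace the alkyne by the more reactive allene. The fallback sets out from 11. Reaction with methyl buta-2,3-dienoate F1 at 60 to 80 °C in toluene should form the same two ring bonds at the conjugated double bond of the allene and give methyl 4-[3,6-bis(benzyloxy)-4-methoxy-2-methylbenzoyloxy]-2-methoxy-3-methyl-6-methylidene-2-(trimethylsilyloxy)cyclohex-3-ene-1-carboxylate F2. Acid then removes methanol and silanol and moves the exocyclic double bond into the ring, which returns to the route at 15. If diene 11 cannot be used at all, the fallback under step 6 applies.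

**Step 6.** The amide base may remove a proton from the C6' methyl group, which is ortho to the ester on the aroyl ring, and the lithium dienolate may expel the aroate before silicon traps it; the Z isomer of 10 may also be deprotonated slowly. Fallback: take the aroyl group out of the strong-base step and esterify after ring A is made. The fallback sets out from 8. Me3SiCl and Et3N give methyl 2-methyl-3-(trimethylsilyloxy)but-2-enoate F3, and LiN(i-Pr)2 then Me3SiCl give 1-methoxy-2-methyl-1,3-bis(trimethylsilyloxy)buta-1,3-diene F4, a diene of the established bis-silyloxy class. Heating F4 with 12 and acidic work-up should form the same C1–C2 and C5–C6 bonds and give methyl 2,4-dihydroxy-3,6-dimethylbenzoate F5, which can also be bought. Acylation of its unchelated C4 phenol with acid chloride 9 (pyridine, CH2Cl2) returns to the route at 15.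

**Step 9.** The free hydroquinone of 16 may be O-formylated or oxidised under the Lewis acid, and some attack at C5 of ring A cannot be excluded. Fallback: avoid a free hydroquinone at the formylation stage by changing the order of deprotection. The fallback sets out from 15. MgBr2·OEt2 in toluene/Et2O removes selectively the benzyl ether ortho to the ester carbonyl and gives methyl 4-[3-(benzyloxy)-6-hydroxy-4-methoxy-2-methylbenzoyloxy]-2-hydroxy-3,6-dimethylbenzoate F6. Ortho-formylation at C3' as in step 9 gives methyl 4-[3-(benzyloxy)-5-formyl-6-hydroxy-4-methoxy-2-methylbenzoyloxy]-2-hydroxy-3,6-dimethylbenzoate F7. Excess BCl3 at −78 to 0 °C then cleaves both the remaining benzyl ether and the methyl ether beside the aldehyde, which returns to the route at 18.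

**Step 10.** Boron-mediated cleavage may spread to the aryl ester, or the aldehyde may not survive as its boron chelate. Fallback: remove the methyl group before the aldehyde is present. The fallback sets out from 16. BCl3 with Bu4NI in CH2Cl2 at −78 to 0 °C, a combination that cleaves unactivated aryl methyl ethers and spares esters, gives methyl 2-hydroxy-3,6-dimethyl-4-(3,4,6-trihydroxy-2-methylbenzoyloxy)benzoate F8, handled under argon. Rieche formylation at C3', now between two phenols, returns to the route at 18.

**Step 3.** The bulky iminium electrophile may react slowly at a carbon flanked by a benzyloxy and a methyl group, and prolonged heating may then bring attack at the carbon between the two alkoxy groups. Fallback: halogenation and carboxylation in place of formylation and oxidation. The fallback sets out from 5. NBS in MeCN at 0 °C, a small and strongly para-directing electrophile, gives 1,4-bis(benzyloxy)-2-bromo-5-methoxy-3-methylbenzene F9. Bromine–lithium exchange with n-BuLi in THF at −78 °C and quenching with CO2 returns to the route at 7, passing 6 by.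

## Further compounds

F1 | step 7 | methyl buta-2,3-dienoate | C=C=CC(=O)OC
F2 | step 7 | methyl 4-[3,6-bis(benzyloxy)-4-methoxy-2-methylbenzoyloxy]-2-methoxy-3-methyl-6-methylidene-2-(trimethylsilyloxy)cyclohex-3-ene-1-carboxylate (mixture of diastereomers) | COC(=O)C1C(=C)CC(OC(=O)c2c(C)c(OCc3ccccc3)c(OC)cc2OCc2ccccc2)=C(C)C1(OC)O[Si](C)(C)C
F3 | step 6 | methyl 2-methyl-3-(trimethylsilyloxy)but-2-enoate (E/Z mixture) | C[Si](C)(C)OC(C)=C(C)C(=O)OC
F4 | step 6 | 1-methoxy-2-methyl-1,3-bis(trimethylsilyloxy)buta-1,3-diene | COC(O[Si](C)(C)C)=C(C)C(=C)O[Si](C)(C)C
F5 | step 6 | methyl 2,4-dihydroxy-3,6-dimethylbenzoate | COC(=O)c1c(C)cc(O)c(C)c1O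
F6 | step 9 | methyl 4-[3-(benzyloxy)-6-hydroxy-4-methoxy-2-methylbenzoyloxy]-2-hydroxy-3,6-dimethylbenzoate | COC(=O)c1c(C)cc(OC(=O)c2c(C)c(OCc3ccccc3)c(OC)cc2O)c(C)c1O
F7 | step 9 | methyl 4-[3-(benzyloxy)-5-formyl-6-hydroxy-4-methoxy-2-methylbenzoyloxy]-2-hydroxy-3,6-dimethylbenzoate | COC(=O)c1c(C)cc(OC(=O)c2c(C)c(OCc3ccccc3)c(OC)c(C=O)c2O)c(C)c1O
F8 | step 10 | methyl 2-hydroxy-3,6-dimethyl-4-(3,4,6-trihydroxy-2-methylbenzoyloxy)benzoate | COC(=O)c1c(C)cc(OC(=O)c2c(C)c(O)c(O)cc2O)c(C)c1O
F9 | step 3 | 1,4-bis(benzyloxy)-2-bromo-5-methoxy-3-methylbenzene | COc1cc(OCc2ccccc2)c(Br)c(C)c1OCc1ccccc1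
A1 | alternative 1 | methyl 4-[3-(benzyloxy)-4,6-dihydroxy-2-methylbenzoyloxy]-2-hydroxy-3,6-dimethylbenzoate | COC(=O)c1c(C)cc(OC(=O)c2c(C)c(OCc3ccccc3)c(O)cc2O)c(C)c1O
A2 | alternative 1 | 6-[3-(benzyloxy)-2,4-dioxopentyl]-2,2-dimethyl-4H-1,3-dioxin-4-one (racemic) | CC(=O)C(OCc1ccccc1)C(=O)CC1=CC(=O)OC(C)(C)O1
A3 | alternative 1 | methyl 2,4-dihydroxy-3,6-dimethylbenzoate | COC(=O)c1c(C)cc(O)c(C)c1O
A4 | alternative 2 | methyl 4-(3,6-dihydroxy-4-methoxy-2-methylbenzoyloxy)-2-hydroxy-3,6-dimethylbenzoate | COC(=O)c1c(C)cc(OC(=O)c2c(C)c(O)c(OC)cc2O)c(C)c1O
A5 | alternative 2 | 4-methoxy-2-(trimethylsilyloxy)furan | COc1coc(O[Si](C)(C)C)c1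
A6 | alternative 2 | methyl 4-(but-2-ynoyloxy)-2-hydroxy-3,6-dimethylbenzoate | CC#CC(=O)Oc1cc(C)c(C(=O)OC)c(O)c1C
A7 | alternative 3 | methyl 4-[3,6-bis(benzyloxy)-5-formyl-4-methoxy-2-methylbenzoyloxy]-2-hydroxy-3,6-dimethylbenzoate | COC(=O)c1c(C)cc(OC(=O)c2c(C)c(OCc3ccccc3)c(OC)c(C=O)c2OCc2ccccc2)c(C)c1O
A8 | alternative 3 | 2,5-bis(benzyloxy)-3-iodo-6-methoxy-4-methylbenzaldehyde | O=Cc1c(OCc2ccccc2)c(I)c(C)c(OCc2ccccc2)c1OC
A9 | alternative 3 | carbon monoxide | [C-]#[O+]
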